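The pyranone ring of the (2S)-flavanone is opened at C4–C4a (Friedel–Crafts acylation) and at O1–C2 (Mitsunobu etherification with inversion), leaving ring A as a phenol and a commercial (R)-β-hydroxy ester that brings C2, C3, C4 and the 2-phenyl ring.
The route rests on ring A (C4a, C5, C6, C7, C8, C8a): a 1,3,5-trioxygenated benzene in which only the oxygen on C8a (O1) is not a methyl ether and C8a is the neighbour of the side-chain carbon C8; a cyclobutenone plus ynol ether benzannulation (new bonds C8a–C8, C7–C6 and C8a–C4a) builds this ring with the C8a hydroxyl free.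
The ynol ether oxygen (later C7–O) is carried as a triisopropylsilyl ether: such ynol ethers are made in one flask from terminal alkynes, so the (S)-alkyne comes from methacrolein by asymmetric allenylboration, and silicon is exchanged for methyl once O1 is alkylated.
Order of ring formation: ring A (step 6), then the pyranone ring (step 10); the side-chain stereocentre is set in step 1 and C2 in step 7.

Key step: step 6

Assumption: the SMILES is read as (S) at the side-chain carbinol and (S) at C2, and the silyl-for-methyl change on the ynol ether oxygen is treated as a change of O-substituent only.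

Step 1
Reactants: 1 methacrolein; 2 propargyl bromide
Product: 6 (S)-2-methylhex-1-en-5-yn-3-ol, via allenylmagnesium bromide 3 (not isolated), via B-allenyldiisopinocampheylborane 4 (not isolated), via borinate ester 5 (not isolated)
Conditions: 2, Mg, HgCl2 (cat.), Et2O, 0 °C; (−)-B-methoxydiisopinocampheylborane [(−)-Ipc2BOMe, from (+)-α-pinene], Et2O, −78 °C to rt; 1, −78 °C; then NaOH (3 M aq), H2O2 (30%), 0 °C to rt
Reagents that add atoms: none
Why: Asymmetric allenylboration (Brown type): allenylborane 4 transfers its γ-carbon through a closed six-membered transition state with allenyl-to-propargyl transposition, and the isopinocampheyl groups derived from (+)-α-pinene should direct attack to the Si face of the aldehyde, which sets the (S)-carbinol before oxidative work-up cleaves borinate 5.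

Step 2
Reactants: 6 (S)-2-methylhex-1-en-5-yn-3-ol
Product: 7 (S)-tert-butyldimethyl[(2-methylhex-1-en-5-yn-3-yl)oxy]silane
Conditions: t-BuMe2SiCl, imidazole, DMF, rt
Reagents that add atoms: tert-butyldimethylsilyl chloride, CC(C)(C)[Si](C)(C)Cl
Why: Silyl ether formation on a secondary alcohol masks the carbinol for the anionic and thermal steps that follow and does not touch the stereocentre.

Step 3
Reactants: 7 (S)-tert-butyldimethyl[(2-methylhex-1-en-5-yn-3-yl)oxy]silane
Product: 10 (S)-tert-butyldimethyl({2-methyl-6-[(triisopropylsilyl)oxy]hex-1-en-5-yn-3-yl}oxy)silane, via lithium acetylide 8 (not isolated), via lithium ynolate 9 (not isolated)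
Conditions: n-BuLi, THF, −78 °C; LiOOt-Bu (from t-BuOOH and LiN(SiMe3)2, THF, −78 °C), −78 to 0 °C; i-Pr3SiOTf, −78 to 0 °C
Reagents that add atoms: tert-butyl hydroperoxide, CC(C)(C)OO; triisopropylsilyl trifluoromethanesulfonate, CC(C)[Si](C(C)C)(C(C)C)OS(=O)(=O)C(F)(F)F
Why: Oxygenation of a lithium acetylide by lithium tert-butyl peroxide (attack on the O–O bond) gives the lithium ynolate, which the bulky silyl triflate traps on oxygen; this is the known one-flask conversion of terminal alkynes into triisopropylsilyloxyalkynes and tolerates silyl ethers and isolated alkenes.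

Step 4
Reactants: 11 3-ethoxycyclobut-2-en-1-one
Product: 12 cyclobutane-1,3-dione
Conditions: HCl (2 M aq), 0 °C to rt; freeze-drying
Reagents that add atoms: water, O
Why: Acid hydrolysis of a vinylogous ester (addition of water at C3, loss of ethanol) should give the dione, which is used at once because it is a strong carbon acid of limited shelf life.

Step 5
Reactants: 12 cyclobutane-1,3-dione
Product: 13 3-methoxycyclobut-2-en-1-one
Conditions: Me3SiCHN2 (1.05 equiv), MeOH–Et2O (1:4), 0 °C
Reagents that add atoms: (trimethylsilyl)diazomethane, C[Si](C)(C)C=[N+]=[N-]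
Why: O-Methylation of the acidic enol by the methyldiazonium ion released from the silyldiazomethane in methanol (diazoalkane esterification type) re-forms the vinylogous ester without acid or alkoxide, either of which tends to open the strained ring at the carbonyl group.

Step 6
Reactants: 13 3-methoxycyclobut-2-en-1-one; 10 (S)-tert-butyldimethyl({2-methyl-6-[(triisopropylsilyl)oxy]hex-1-en-5-yn-3-yl}oxy)silane
Product: 18 2-[(2S)-2-(tert-butyldimethylsilyloxy)-3-methylbut-3-enyl]-5-methoxy-3-(triisopropylsilyloxy)phenol, via vinylketene 14 (not isolated), via vinylcyclobutenone 15 (not isolated), via dienylketene 16 (not isolated), via cyclohexadienone 17 (not isolated)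
Conditions: 13 (1.3 equiv, in portions), toluene, 80 °C then 110 °C, sealed tube
Reagents that add atoms: none
Why: Heating opens cyclobutenone 13 by 4π-electrocyclic cleavage to vinylketene 14, whose electrophilic carbonyl carbon (future C8a) adds to the nucleophilic, oxygen-free carbon of the silyl ynol ether (C8) in a [2+2] cycloaddition while the ketene α-carbon (C6) bonds to the oxygenated alkyne carbon (C7), giving vinylcyclobutenone 15. A second 4π opening gives dienylketene 16, which closes ring A by a thermal 6π-electrocyclization (forming C8a–C4a) to dienone 17 and tautomerises to phenol 18. The closest known reaction type is the Danheiser benzannulation of cyclobutenones with trialkylsilyloxyalkynes, and the thermal opening of a 3-oxygenated cyclobutenone is the same event that every such annulation passes through in its second stage (15 to 16). No stereocentre is formed: the sp3 ring carbon of 15 is lost on aromatisation and the silyl-protected carbinol is not touched. The step needs regioselectivity, which the opposite polarisation of ketene and ynol ether should secure so that the free hydroxyl ends on C8a next to the side chain and the silyl ether on C7, and it needs chemoselectivity, which should hold because the isolated 1,1-disubstituted alkene is far less nucleophilic than the ynol ether.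

Step 7
Reactants: 18 2-[(2S)-2-(tert-butyldimethylsilyloxy)-3-methylbut-3-enyl]-5-methoxy-3-(triisopropylsilyloxy)phenol; 19 ethyl (R)-3-hydroxy-3-phenylpropanoate
Product: 20 ethyl (3S)-3-{2-[(2S)-2-(tert-butyldimethylsilyloxy)-3-methylbut-3-enyl]-5-methoxy-3-(triisopropylsilyloxy)phenoxy}-3-phenylpropanoate
Conditions: PPh3, DIAD, toluene, 0 °C to rt
Reagents that add atoms: none
Why: Mitsunobu etherification: the free C8a phenol displaces the oxyphosphonium of the benzylic alcohol by SN2 with inversion, so the (R)-alcohol should give the (S)-ether carbon that becomes C2, and toluene at low temperature limits the competing elimination to ethyl cinnamate.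

Step 8
Reactants: 20 ethyl (3S)-3-{2-[(2S)-2-(tert-butyldimethylsilyloxy)-3-methylbut-3-enyl]-5-methoxy-3-(triisopropylsilyloxy)phenoxy}-3-phenylpropanoate
Product: 22 ethyl (3S)-3-{2-[(2S)-2-(tert-butyldimethylsilyloxy)-3-methylbut-3-enyl]-3,5-dimethoxyphenoxy}-3-phenylpropanoate, via tetrabutylammonium phenoxide 21 (not isolated)
Conditions: Bu4NF (1.05 equiv), THF, 0 °C; then MeI, 0 °C to rt
Reagents that add atoms: iodomethane, CI
Why: Fluoride cleaves the aryl silyl ether (phenoxide leaving group) much faster than the hindered secondary alkyl silyl ether, and phenoxide 21 is methylated in the same flask (Williamson ether synthesis), which completes the C5/C7 dimethoxy pattern.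

Step 9
Reactants: 22 ethyl (3S)-3-{2-[(2S)-2-(tert-butyldimethylsilyloxy)-3-methylbut-3-enyl]-3,5-dimethoxyphenoxy}-3-phenylpropanoate
Product: 23 (3S)-3-{2-[(2S)-2-(tert-butyldimethylsilyloxy)-3-methylbut-3-enyl]-3,5-dimethoxyphenoxy}-3-phenylpropanoic acid
Conditions: LiOH·H2O, THF–H2O (3:1), 0 °C to rt; then HCl (0.5 M aq) to pH 4, 0 °C
Reagents that add atoms: lithium hydroxide, [Li+].[OH-]
Why: Saponification (acyl substitution by hydroxide) at low temperature, where attack at the ester carbonyl should be much faster than α-deprotonation and loss of the aryloxide.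

Step 10
Reactants: 23 (3S)-3-{2-[(2S)-2-(tert-butyldimethylsilyloxy)-3-methylbut-3-enyl]-3,5-dimethoxyphenoxy}-3-phenylpropanoic acid
Product: 25 (2S)-8-[(2S)-2-(tert-butyldimethylsilyloxy)-3-methylbut-3-enyl]-5,7-dimethoxy-2-phenyl-2,3-dihydro-4H-chromen-4-one, via mixed trifluoroacetic anhydride 24 (not isolated)
Conditions: (CF3CO)2O (1.3 equiv), CH2Cl2, −20 °C to rt; NaHCO3 (aq) quench
Reagents that add atoms: none
Why: Intramolecular Friedel–Crafts acylation through the mixed trifluoroacetic anhydride: the tether allows only the six-membered closure onto C4a, which is ortho to O1 and C5–OMe and para to C7–OMe, so the pyranone ring should close at low temperature without a metal Lewis acid and without involving the C2 stereocentre.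

Step 11
Reactants: 25 (2S)-8-[(2S)-2-(tert-butyldimethylsilyloxy)-3-methylbut-3-enyl]-5,7-dimethoxy-2-phenyl-2,3-dihydro-4H-chromen-4-one
Product: 26 (2S)-8-[(2S)-2-hydroxy-3-methylbut-3-enyl]-5,7-dimethoxy-2-phenyl-2,3-dihydro-4H-chromen-4-one
Conditions: HF·pyridine, pyridine, THF, 0 °C to rt
Reagents that add atoms: none
Why: Fluoride-mediated desilylation under buffered, weakly acidic conditions should free the allylic alcohol without the base-induced ring opening to the chalcone that would racemise C2.

Compound list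
1 | methacrolein | C=C(C)C=O | starting material
2 | propargyl bromide | C#CCBr | starting material
3 | allenylmagnesium bromide | C=C=C[Mg]Br | intermediate
4 | B-allenyldiisopinocampheylborane (isopinocampheyl groups from (+)-α-pinene) | C=C=CB([C@@H]1C[C@@H]2C[C@H]([C@H]1C)C2(C)C)[C@@H]1C[C@@H]2C[C@H]([C@H]1C)C2(C)C | intermediate
5 | (S)-2-methylhex-1-en-5-yn-3-yl diisopinocampheylborinate | C=C(C)[C@H](CC#C)OB([C@@H]1C[C@@H]2C[C@H]([C@H]1C)C2(C)C)[C@@H]1C[C@@H]2C[C@H]([C@H]1C)C2(C)C | intermediate
6 | (S)-2-methylhex-1-en-5-yn-3-ol | C=C(C)[C@@H](O)CC#C | intermediate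
7 | (S)-tert-butyldimethyl[(2-methylhex-1-en-5-yn-3-yl)oxy]silane | C=C(C)[C@@H](O[Si](C)(C)C(C)(C)C)CC#C | intermediate
8 | lithium acetylide of 7 | C=C(C)[C@@H](O[Si](C)(C)C(C)(C)C)CC#C[Li] | intermediate
9 | lithium ynolate from 8 | C=C(C)[C@@H](O[Si](C)(C)C(C)(C)C)CC#CO[Li] | intermediate
10 | (S)-tert-butyldimethyl({2-methyl-6-[(triisopropylsilyl)oxy]hex-1-en-5-yn-3-yl}oxy)silane | C=C(C)[C@@H](O[Si](C)(C)C(C)(C)C)CC#CO[Si](C(C)C)(C(C)C)C(C)C | intermediate
11 | 3-ethoxycyclobut-2-en-1-one | CCOC1=CC(=O)C1 | starting material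
12 | cyclobutane-1,3-dione | O=C1CC(=O)C1 | intermediate
13 | 3-methoxycyclobut-2-en-1-one | COC1=CC(=O)C1 | intermediate
14 | 3-methoxybuta-1,3-dien-1-one (vinylketene) | C=C(OC)C=C=O | intermediate
15 | 2-[(2S)-2-(tert-butyldimethylsilyloxy)-3-methylbut-3-enyl]-4-(1-methoxyethenyl)-3-(triisopropylsilyloxy)cyclobut-2-en-1-one (both configurations at C4) | O=C1C(C[C@H](O[Si](C)(C)C(C)(C)C)C(C)=C)=C(O[Si](C(C)C)(C(C)C)C(C)C)C1C(OC)=C | intermediate
16 | dienylketene from 15 (ketene and methoxyvinyl groups cis on the central double bond) | O=C=C(C[C@H](O[Si](C)(C)C(C)(C)C)C(C)=C)/C(O[Si](C(C)C)(C(C)C)C(C)C)=C\C(OC)=C | intermediate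
17 | 2-[(2S)-2-(tert-butyldimethylsilyloxy)-3-methylbut-3-enyl]-5-methoxy-3-(triisopropylsilyloxy)cyclohexa-2,4-dien-1-one | O=C1CC(OC)=CC(O[Si](C(C)C)(C(C)C)C(C)C)=C1C[C@H](O[Si](C)(C)C(C)(C)C)C(C)=C | intermediate
18 | 2-[(2S)-2-(tert-butyldimethylsilyloxy)-3-methylbut-3-enyl]-5-methoxy-3-(triisopropylsilyloxy)phenol | C=C(C)[C@@H](O[Si](C)(C)C(C)(C)C)Cc1c(O[Si](C(C)C)(C(C)C)C(C)C)cc(OC)cc1O | intermediate
19 | ethyl (R)-3-hydroxy-3-phenylpropanoate | O[C@@H](c1ccccc1)CC(=O)OCC | starting material
20 | ethyl (3S)-3-{2-[(2S)-2-(tert-butyldimethylsilyloxy)-3-methylbut-3-enyl]-5-methoxy-3-(triisopropylsilyloxy)phenoxy}-3-phenylpropanoate | C=C(C)[C@@H](O[Si](C)(C)C(C)(C)C)Cc1c(O[Si](C(C)C)(C(C)C)C(C)C)cc(OC)cc1O[C@H](c1ccccc1)CC(=O)OCC | intermediate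
21 | tetrabutylammonium phenoxide from 20 | C=C(C)[C@@H](O[Si](C)(C)C(C)(C)C)Cc1c([O-])cc(OC)cc1O[C@H](c1ccccc1)CC(=O)OCC.CCCC[N+](CCCC)(CCCC)CCCC | intermediate
22 | ethyl (3S)-3-{2-[(2S)-2-(tert-butyldimethylsilyloxy)-3-methylbut-3-enyl]-3,5-dimethoxyphenoxy}-3-phenylpropanoate | C=C(C)[C@@H](O[Si](C)(C)C(C)(C)C)Cc1c(OC)cc(OC)cc1O[C@H](c1ccccc1)CC(=O)OCC | intermediate
23 | (3S)-3-{2-[(2S)-2-(tert-butyldimethylsilyloxy)-3-methylbut-3-enyl]-3,5-dimethoxyphenoxy}-3-phenylpropanoic acid | C=C(C)[C@@H](O[Si](C)(C)C(C)(C)C)Cc1c(OC)cc(OC)cc1O[C@H](c1ccccc1)CC(=O)O | intermediate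
24 | mixed trifluoroacetic anhydride of 23 | C=C(C)[C@@H](O[Si](C)(C)C(C)(C)C)Cc1c(OC)cc(OC)cc1O[C@H](c1ccccc1)CC(=O)OC(=O)C(F)(F)F | intermediate
25 | (2S)-8-[(2S)-2-(tert-butyldimethylsilyloxy)-3-methylbut-3-enyl]-5,7-dimethoxy-2-phenyl-2,3-dihydro-4H-chromen-4-one | C=C(C)[C@@H](O[Si](C)(C)C(C)(C)C)Cc1c(OC)cc(OC)c2c1O[C@H](c1ccccc1)CC2=O | intermediate
26 | (2S)-8-[(2S)-2-hydroxy-3-methylbut-3-enyl]-5,7-dimethoxy-2-phenyl-2,3-dihydro-4H-chromen-4-one (CNP0171002.1) | C=C(C)[C@@H](O)Cc1c(OC)cc(OC)c2c1O[C@H](c1ccccc1)CC2=O | target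

Total step count: 11.
Longest linear sequence: 9 steps (1, 2, 3, 6, 7, 8, 9, 10, 11).

Steps most likely to fail

Step 6. The vinylogous-ester cyclobutenone 13 may open only at temperatures at which silyl ynol ether 10 rearranges to a silylketene, and the ketene may dimerise or acylate the product phenol. The fallback sets out from 10 and comes back to the route at 18: the same vinylketene 14 is generated at room temperature by a photochemical Wolff rearrangement instead of by ring opening. Commercial 3,3-dimethoxybutan-2-one loses methanol on distillation from catalytic TsOH to give 3-methoxybut-3-en-2-one F1. Its lithium enolate (LiN(SiMe3)2, THF, −78 °C) is acylated with 2,2,2-trifluoroethyl trifluoroacetate to 1,1,1-trifluoro-5-methoxyhex-5-ene-2,4-dione F2, and detrifluoroacetylative diazo transfer (MsN3, Et3N, H2O, MeCN) should give 1-diazo-3-methoxybut-3-en-2-one F3. Irradiation of F3 with 10 (CH2Cl2, 254 nm, rt), then warming to 80 °C, should give 18 through 14, 15, 16 and 17; this diazo ketone variant of the benzannulation is known with silyloxyalkynes.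

Step 7. The activated β-hydroxy ester may eliminate to ethyl cinnamate faster than the ortho-substituted, weakly acidic phenol attacks, and ionisation at the benzylic carbon may erode the inversion. The fallback sets out from 18 and comes back to the route at 23: the ether is formed with commercial (R)-3-chloro-1-phenylpropan-1-ol, which has no acidifying carbonyl group and is an established Mitsunobu partner for ortho-substituted phenols. PPh3, DIAD, toluene should give, with inversion, the silyl-protected aryl (1S)-3-chloro-1-phenylpropyl ether F4. Bu4NF then MeI, as in step 8, gives the dimethoxy chloride F5. CsOAc, NaI (cat.), DMF, 70 °C gives the acetate F6, and K2CO3, MeOH gives the primary alcohol F7. TEMPO, PhI(OAc)2, CH2Cl2 gives the aldehyde F8, and Pinnick oxidation (NaClO2, NaH2PO4, 2-methylbut-2-ene, t-BuOH–H2O) gives acid 23.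

Step 10. The trifluoroacetic acid released may remove the silyl ether or add to the isopropenyl group, the benzylic C2–O bond may ionise (epimerisation or loss of the aryl ether), and the activated ring may be trifluoroacetylated. The fallback sets out from 23 and comes back to the route at 25: the acyl donor is changed to a nitrilium ion formed under pyridine-buffered conditions. MeNH2·HCl, EDC·HCl, HOBt, i-Pr2NEt, CH2Cl2 gives the N-methylamide F9. Tf2O, 2-fluoropyridine, CH2Cl2, −78 to 0 °C should close the ring at C4a (Bischler–Napieralski-type acylation) to the cyclic N-methyl ketimine F10, which aqueous NaOAc–AcOH hydrolyses to 25.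

Further compounds
F1 | step 6 | 3-methoxybut-3-en-2-one | C=C(OC)C(C)=O
F2 | step 6 | 1,1,1-trifluoro-5-methoxyhex-5-ene-2,4-dione | C=C(OC)C(=O)CC(=O)C(F)(F)F
F3 | step 6 | 1-diazo-3-methoxybut-3-en-2-one | C=C(OC)C(=O)C=[N+]=[N-]
F4 | step 7 | tert-butyl{[(2S)-1-{2-[(1S)-3-chloro-1-phenylpropoxy]-4-methoxy-6-(triisopropylsilyloxy)phenyl}-3-methylbut-3-en-2-yl]oxy}dimethylsilane | C=C(C)[C@@H](O[Si](C)(C)C(C)(C)C)Cc1c(O[Si](C(C)C)(C(C)C)C(C)C)cc(OC)cc1O[C@H](c1ccccc1)CCCl
F5 | step 7 | tert-butyl{[(2S)-1-{2-[(1S)-3-chloro-1-phenylpropoxy]-4,6-dimethoxyphenyl}-3-methylbut-3-en-2-yl]oxy}dimethylsilane | C=C(C)[C@@H](O[Si](C)(C)C(C)(C)C)Cc1c(OC)cc(OC)cc1O[C@H](c1ccccc1)CCCl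
F6 | step 7 | (3S)-3-{2-[(2S)-2-(tert-butyldimethylsilyloxy)-3-methylbut-3-enyl]-3,5-dimethoxyphenoxy}-3-phenylpropyl acetate | C=C(C)[C@@H](O[Si](C)(C)C(C)(C)C)Cc1c(OC)cc(OC)cc1O[C@H](c1ccccc1)CCOC(C)=O
F7 | step 7 | (3S)-3-{2-[(2S)-2-(tert-butyldimethylsilyloxy)-3-methylbut-3-enyl]-3,5-dimethoxyphenoxy}-3-phenylpropan-1-ol | C=C(C)[C@@H](O[Si](C)(C)C(C)(C)C)Cc1c(OC)cc(OC)cc1O[C@H](c1ccccc1)CCO
F8 | step 7 | (3S)-3-{2-[(2S)-2-(tert-butyldimethylsilyloxy)-3-methylbut-3-enyl]-3,5-dimethoxyphenoxy}-3-phenylpropanal | C=C(C)[C@@H](O[Si](C)(C)C(C)(C)C)Cc1c(OC)cc(OC)cc1O[C@H](c1ccccc1)CC=O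
F9 | step 10 | (3S)-3-{2-[(2S)-2-(tert-butyldimethylsilyloxy)-3-methylbut-3-enyl]-3,5-dimethoxyphenoxy}-N-methyl-3-phenylpropanamide | C=C(C)[C@@H](O[Si](C)(C)C(C)(C)C)Cc1c(OC)cc(OC)cc1O[C@H](c1ccccc1)CC(=O)NC
F10 | step 10 | (2S)-8-[(2S)-2-(tert-butyldimethylsilyloxy)-3-methylbut-3-enyl]-5,7-dimethoxy-N-methyl-2-phenyl-2,3-dihydro-4H-chromen-4-imine | C=C(C)[C@@H](O[Si](C)(C)C(C)(C)C)Cc1c(OC)cc(OC)c2c1O[C@H](c1ccccc1)CC2=NC
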